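## Retrosynthetic overview
1. The cyclopropane is the only ring and is closed last. One carbon, C1′ (bearing H and the C19 alkenyl group), is added across C2=C3 of geranylgeraniol 1, whose E geometry already places CH2OH and CH3 cis.
2. C1′ is delivered as a carbene equivalent released from a diazo group. The strategic bond to make is therefore C1′=N, in hydrazone 3 formed from geranylgeranial 2. The nitrogen later leaves as N2.
3. Aldehyde 2 comes from 1 by allylic oxidation, so both C20 halves derive from one commercial alcohol.
4. All three stereocentres are set in the ring-forming step, on a zinc alkoxide of 1 bound to a tartramide dioxaborolane.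

Assumption: all-E geranylgeraniol (annatto-derived bulk material, passed through a silica plug) is treated as a cheap purchasable starting material. Unprimed locants refer to the alcohol half and primed locants to the carbene half.

## Route

Step 1
Reactants: 1 (2E,6E,10E)-geranylgeraniol
Product: 2 (2E,6E,10E)-geranylgeranial
Conditions: activated MnO2 (15 equiv), hexane, 0 °C → rt, 2 h; filter through Celite
Reagents that add atoms: none
Why: Heterogeneous MnO2 allylic oxidation stops at the enal, keeps the 2E geometry, leaves the three isolated trisubstituted alkenes untouched, and creates no stereocentre.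

Step 2
Reactants: 2 (2E,6E,10E)-geranylgeranial
Product: 3 geranylgeranial hydrazone
Conditions: 2 added slowly to N2H4·H2O (8 equiv), Et3N (2 equiv), EtOH, 0 °C → rt, 1 h; used crude after extraction
Reagents that add atoms: hydrazine (as monohydrate), NN
Why: Hydrazone formation (carbonyl condensation) makes the C1′=N bond on which the route rests, because it turns the electrophilic aldehyde carbon into the later carbene carbon with N2 as a traceless leaving group; inverse addition into excess hydrazine at 0 °C limits azine formation and aza-Michael closure to the pyrazoline, and no stereocentre is created (the C=N geometry is irrelevant).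

Step 3
Reactants: 3 geranylgeranial hydrazone (2.5 equiv); 1 (2E,6E,10E)-geranylgeraniol (1.0 equiv)
Product: 6 (1R,2R,3R)-prephytoene alcohol, via diazoalkene 4 (not isolated), via iodozinc carbenoid 5 (not isolated)
Conditions: (a) 3, activated MnO2 (8 equiv), 4 Å MS, CH2Cl2, −10 °C, 20 min, cold filtration to a red solution of 4. (b) 1, Et2Zn (1.05 equiv), CH2Cl2, −15 °C; then (4S,5S)-2-butyl-N,N,N′,N′-tetramethyl-1,3,2-dioxaborolane-4,5-dicarboxamide (1.2 equiv); then ZnI2 (1.0 equiv, in Et2O); solution of 4 added over 3 h, −15 → 0 °C; sat. aq NH4Cl, water wash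
Reagents that add atoms: none
Why: Proposed new method: reagent-controlled enantioselective alkenylcarbenoid Simmons–Smith-type cyclopropanation. MnO2 dehydrogenates 3 to 4, and ZnI2 captures 4 with loss of N2 to give the α-iodo allylic zinc carbenoid 5; the ethylzinc alkoxide of 1 and the dioxaborolane form an ate complex whose alkoxide O and amide C=O chelate the zinc of 5, so CH(alkenyl) reaches only the adjacent C2=C3 bond because the remote trisubstituted alkenes have no anchor; transfer is concerted, so the E-alkene gives CH2OH and CH3 cis; the (4S,5S) controller is chosen because its (4R,5R) enantiomer converts (E)-cinnamyl alcohol into the (1S,2S)-cyclopropylmethanol, so the opposite face is attacked here and gives 1R,2R; the alkenyl group points away from the CH2O–B/Zn cluster and the cis-methyl, which gives 3R with the alkenyl group trans to CH2OH; ZnI2 is regenerated. The closest known reaction types are the dioxaborolane-controlled Simmons–Smith reaction with CH2, alkyl (gem-diiodide-derived) and aryl (aryldiazomethane/zinc halide-derived) carbenoids, and the non-asymmetric ZnI2-catalysed addition of polyprenyl diazoalkenes to polyprenols; what has not been shown is an alkenyl zinc carbenoid on a trisubstituted allylic alcohol under chiral reagent control.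

## Compound list
1 | (2E,6E,10E)-geranylgeraniol | CC(C)=CCC/C(C)=C/CC/C(C)=C/CC/C(C)=C/CO | starting material
2 | (2E,6E,10E)-geranylgeranial | CC(C)=CCC/C(C)=C/CC/C(C)=C/CC/C(C)=C/C=O | intermediate
3 | (2E,6E,10E)-geranylgeranial hydrazone (drawn as the E C=N isomer) | CC(C)=CCC/C(C)=C/CC/C(C)=C/CC/C(C)=C/C=N/N | intermediate
4 | (2E,6E,10E)-1-diazo-3,7,11,15-tetramethylhexadeca-2,6,10,14-tetraene | CC(C)=CCC/C(C)=C/CC/C(C)=C/CC/C(C)=C/C=[N+]=[N-] | intermediate (not isolated)
5 | iodo[(2E,6E,10E)-1-iodo-3,7,11,15-tetramethylhexadeca-2,6,10,14-tetraen-1-yl]zinc | CC(C)=CCC/C(C)=C/CC/C(C)=C/CC/C(C)=C/C(I)[Zn]I | intermediate (not isolated)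
6 | (1R,2R,3R)-prephytoene alcohol, [(1R,2R,3R)-2-methyl-3-[(1E,5E,9E)-2,6,10,14-tetramethylpentadeca-1,5,9,13-tetraenyl]-2-[(3E,7E)-4,8,12-trimethyltrideca-3,7,11-trienyl]cyclopropyl]methanol | CC(C)=CCC/C(C)=C/CC/C(C)=C/CC/C(C)=C/[C@@H]1[C@@H](CO)[C@]1(C)CC/C=C(\C)CC/C=C(\C)CCC=C(C)C | target

## Step count and risks
Total steps: 3. Longest linear sequence: 3 (1 → 2 → 3 → 6). Compound 1 enters a second time in step 3.

**Most likely to fail: step 3 (the new step).**
- Diazoalkene 4 electrocyclises to a 3H-pyrazole above about 0 °C.
- Carbenoid 5 can dimerise to phytoene-type trienes or give azine.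
- A 1,3-zinc shift in the allylic carbenoid could erode the 2′E geometry.
- The anti/syn ratio at C3 and the ee are untested for an alkenyl carbenoid.

The fallback uses known chemistry, sets out from 4 (made as in step 3a) and 1, and returns at 6. Diazoalkene 4 is added to excess 1 in Et2O with catalytic ZnI2 at 0 °C and no chiral controller. This is the established racemic polyprenol cyclopropanation, and chromatography away from the C3 epimer gives racemic prephytoene alcohol F3. Esterification with (S)-O-methylmandelic acid (DCC, DMAP, CH2Cl2) gives two diastereomers, the (1R,2R,3R)-ester F4 and the (1S,2S,3S)-ester F5, which are separated by preparative HPLC on silica. Saponification of F4 (LiOH, THF/MeOH/H2O) gives 6.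

**Second: step 2.** The free N–H hydrazone of an enal can form azine, close to the 2-pyrazoline, or degrade on storage. The fallback sets out from 2 and returns at 4. Aldehyde 2 is condensed with 2-(trifluoromethyl)benzenesulfonyl hydrazide (THF/MeOH, rt) to the storable N-triftosylhydrazone F2, which cannot form azine. Its sodium salt (NaH, CH2Cl2, −40 → 0 °C) fragments in a low-temperature Bamford–Stevens reaction. After filtration this gives the solution of 4 for step 3b.

**Third: step 1.** MnO2 activity varies from batch to batch, and long contact times cause 2E/2Z isomerisation. The fallback sets out from 1 and returns at 2. PBr3 (0.4 equiv, Et2O, −10 °C) gives geranylgeranyl bromide F1 with the E geometry retained. F1 is then oxidised with N-methylmorpholine N-oxide and NaHCO3 in MeCN/THF at rt. The N-oxide is O-alkylated and the amine is then lost, which delivers 2.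

## Further compounds
F1 | step 1 | (2E,6E,10E)-geranylgeranyl bromide | CC(C)=CCC/C(C)=C/CC/C(C)=C/CC/C(C)=C/CBr
F2 | step 2 | geranylgeranial N-[2-(trifluoromethyl)phenyl]sulfonylhydrazone | CC(C)=CCC/C(C)=C/CC/C(C)=C/CC/C(C)=C/C=N/NS(=O)(=O)c1ccccc1C(F)(F)F
F3 | step 3 | racemic prephytoene alcohol (1:1 mixture of 6 and its enantiomer) | CC(C)=CCC/C(C)=C/CC/C(C)=C/CC/C(C)=C/[C@@H]1[C@@H](CO)[C@]1(C)CC/C=C(\C)CC/C=C(\C)CCC=C(C)C.CC(C)=CCC/C(C)=C/CC/C(C)=C/CC/C(C)=C/[C@H]1[C@H](CO)[C@@]1(C)CC/C=C(\C)CC/C=C(\C)CCC=C(C)C
F4 | step 3 | (1R,2R,3R)-prephytoenyl (S)-2-methoxy-2-phenylacetate | CC(C)=CCC/C(C)=C/CC/C(C)=C/CC/C(C)=C/[C@@H]1[C@@H](COC(=O)[C@@H](OC)c2ccccc2)[C@]1(C)CC/C=C(\C)CC/C=C(\C)CCC=C(C)C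
F5 | step 3 | (1S,2S,3S)-prephytoenyl (S)-2-methoxy-2-phenylacetate | CC(C)=CCC/C(C)=C/CC/C(C)=C/CC/C(C)=C/[C@H]1[C@H](COC(=O)[C@@H](OC)c2ccccc2)[C@@]1(C)CC/C=C(\C)CC/C=C(\C)CCC=C(C)C
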